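**Assumption:** the target has no stereocentre (it is achiral), so no stereocontrol is needed. Rings are lettered A (2,4,6-trihydroxyphenoxy end) to G (3,4,5-trihydroxyphenoxy end). TMP = 2,4,6-trimethoxyphenyl, TIPS = triisopropylsilyl.

## Retrosynthetic overview

1. Target ⇐ global O-demethylation of its octadecamethyl ether. No ring is built: all seven benzene rings come from commercial methoxyarenes and are only joined.
2. Every diaryl ether bond is cut into a 2,6-dioxygenated phenoxide and a 3,4,5-trioxygenated aryl cation synthon. The latter is an aryl(TMP)iodonium salt, in which an innately nucleophilic arene carbon has been made electrophilic.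
3. Key disconnection: rings B–C and D–E are the same two-ring unit. One bifunctional dimeric iodonium salt (ring B iodonium, ring C silyl-masked phenol) is therefore used twice, followed by a dimeric ring F–G iodonium salt.
4. Each dimer comes from 4-iodo-2,6-dimethoxyphenol (O-nucleophile carrying a dormant iodide) and a monomeric iodonium salt; the surviving iodide is then oxidised to the next iodonium.
5. Order of joining: B+C and F+G (dimers), then A+(B–C), then +(D–E), then +(F–G), then demethylation.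

## Route

Step 1
Reactants: 1 2,6-dimethoxyphenol
Product: 2 4-iodo-2,6-dimethoxyphenol
Conditions: NIS, TFA (cat.), MeCN, 0 °C to rt, dark
Reagents that add atoms: N-iodosuccinimide O=C1CCC(=O)N1I
Why: Electrophilic aromatic iodination goes para to the free hydroxyl because both ortho positions carry methoxy groups.

Step 2
Reactants: 3 2,3,4-trimethoxyphenol
Product: 5 triisopropyl(6-iodo-2,3,4-trimethoxyphenoxy)silane, via 6-iodo-2,3,4-trimethoxyphenol 4 (not isolated)
Conditions: NIS, DMF, 0 °C; then imidazole, TIPSCl, 50 °C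
Reagents that add atoms: N-iodosuccinimide O=C1CCC(=O)N1I; triisopropylsilyl chloride CC(C)[Si](Cl)(C(C)C)C(C)C
Why: Hydroxyl-directed electrophilic aromatic iodination occurs ortho to OH (para is blocked, and C6 is also para to the 3-methoxy group), and the phenol is then capped in the same pot by imidazole-mediated silylation so that it survives the later peracid/acid stage.

Step 3
Reactants: 5 triisopropyl(6-iodo-2,3,4-trimethoxyphenoxy)silane
Product: 7 [3,4,5-trimethoxy-2-(triisopropylsilyloxy)phenyl](2,4,6-trimethoxyphenyl)iodonium tosylate, via hydroxy(tosyloxy)iodoarene 6 (not isolated)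
Conditions: mCPBA, TsOH·H2O, MeCN, rt; then 1,3,5-trimethoxybenzene, rt; Et2O trituration
Reagents that add atoms: 1,3,5-trimethoxybenzene COc1cc(OC)cc(OC)c1; p-toluenesulfonic acid monohydrate Cc1ccc(cc1)S(=O)(=O)O.O
Why: One-pot diaryliodonium synthesis: peracid oxidation of the aryl iodide gives a Koser-type λ3-iodane, which undergoes electrophilic aromatic substitution on 1,3,5-trimethoxybenzene, turning ring C carbon 1 into an aryl cation equivalent.

Step 4
Reactants: 2 4-iodo-2,6-dimethoxyphenol; 7 ring C iodonium tosylate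
Product: 8 triisopropyl[6-(4-iodo-2,6-dimethoxyphenoxy)-2,3,4-trimethoxyphenoxy]silane (ring B–C iodide)
Conditions: Cs2CO3, MeCN, 45 °C, Ar
Reagents that add atoms: none
Why: Metal-free O-arylation with a diaryliodonium salt: the phenoxide of 2 (ortho and para positions blocked, so only oxygen reacts) exchanges onto trivalent iodine, and ligand coupling transfers the less electron-rich ring C aryl rather than TMP; the C–I bond of 2 survives because no transition metal is present.

Step 5
Reactants: 8 ring B–C iodide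
Product: 10 {3,5-dimethoxy-4-[3,4,5-trimethoxy-2-(triisopropylsilyloxy)phenoxy]phenyl}(2,4,6-trimethoxyphenyl)iodonium tosylate (ring B–C iodonium salt), via hydroxy(tosyloxy)iodoarene 9 (not isolated)
Conditions: mCPBA (1.05 equiv), TsOH·H2O, MeCN/CH2Cl2, 0 °C to rt; then 1,3,5-trimethoxybenzene; Et2O trituration
Reagents that add atoms: 1,3,5-trimethoxybenzene COc1cc(OC)cc(OC)c1; p-toluenesulfonic acid monohydrate Cc1ccc(cc1)S(=O)(=O)O.O
Why: The same oxidation/electrophilic aromatic substitution sequence as in step 3 activates the dormant iodide on ring B; iodine is oxidised faster than the arene rings, and the iodine sits para to the aryloxy group, so no cyclic iodonium can form.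

Step 6
Reactants: 11 5-iodo-1,2,3-trimethoxybenzene
Product: 13 (3,4,5-trimethoxyphenyl)(2,4,6-trimethoxyphenyl)iodonium tosylate, via hydroxy(tosyloxy)iodoarene 12 (not isolated)
Conditions: mCPBA, TsOH·H2O, MeCN, rt to 40 °C; then 1,3,5-trimethoxybenzene; Et2O trituration
Reagents that add atoms: 1,3,5-trimethoxybenzene COc1cc(OC)cc(OC)c1; p-toluenesulfonic acid monohydrate Cc1ccc(cc1)S(=O)(=O)O.O
Why: One-pot Koser-type oxidation and trapping with 1,3,5-trimethoxybenzene gives the ring G aryl cation equivalent as a bench-stable salt.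

Step 7
Reactants: 2 4-iodo-2,6-dimethoxyphenol; 13 ring G iodonium tosylate
Product: 14 5-iodo-1,3-dimethoxy-2-(3,4,5-trimethoxyphenoxy)benzene (ring F–G iodide)
Conditions: Cs2CO3, MeCN, 45 °C, Ar
Reagents that add atoms: none
Why: Metal-free O-arylation by ligand coupling at trivalent iodine transfers the unhindered 3,4,5-trimethoxyphenyl group (TMP stays on iodine) and leaves the aryl iodide intact.

Step 8
Reactants: 14 ring F–G iodide
Product: 16 [3,5-dimethoxy-4-(3,4,5-trimethoxyphenoxy)phenyl](2,4,6-trimethoxyphenyl)iodonium tosylate (ring F–G iodonium salt), via hydroxy(tosyloxy)iodoarene 15 (not isolated)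
Conditions: mCPBA (1.05 equiv), TsOH·H2O, MeCN/CH2Cl2, 0 °C to rt; then 1,3,5-trimethoxybenzene; Et2O trituration
Reagents that add atoms: 1,3,5-trimethoxybenzene COc1cc(OC)cc(OC)c1; p-toluenesulfonic acid monohydrate Cc1ccc(cc1)S(=O)(=O)O.O
Why: Chemoselective oxidation of iodine to a Koser-type λ3-iodane and immediate electrophilic aromatic substitution on the far more nucleophilic 1,3,5-trimethoxybenzene gives the dimeric aryl cation equivalent.

Step 9
Reactants: 17 2,4,6-trimethoxyphenol; 10 ring B–C iodonium salt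
Product: 18 triisopropyl{6-[2,6-dimethoxy-4-(2,4,6-trimethoxyphenoxy)phenoxy]-2,3,4-trimethoxyphenoxy}silane (ring A–B–C silyl ether)
Conditions: Cs2CO3, MeCN, 45 °C, Ar
Reagents that add atoms: none
Why: Key polarity-reversed diaryl ether formation (metal-free O-arylation with a diaryliodonium salt): the ring B head carbon, innately nucleophilic in an oxygenated arene, is delivered as an aryl cation equivalent to the hindered phenoxide by ligand exchange and ligand coupling at trivalent iodine, with the more electron-rich, more hindered TMP group staying on iodine.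

Step 10
Reactants: 18 ring A–B–C silyl ether; 10 ring B–C iodonium salt
Product: 20 ring A–B–C–D–E silyl ether, via ring A–B–C tetrabutylammonium phenoxide 19 (not isolated)
Conditions: Bu4NF (1.0 equiv), THF, 0 °C; then 10, THF, rt to 40 °C, Ar
Reagents that add atoms: none
Why: Fluoride desilylation gives a naked phenoxide that is O-arylated in situ by the second equivalent of the dimeric iodonium salt (same ligand-coupling mechanism); exactly one equivalent of fluoride and the bulky TIPS group keep the silyl ether of 10 intact.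

Step 11
Reactants: 20 ring A–B–C–D–E silyl ether; 16 ring F–G iodonium salt
Product: 22 octadeca-O-methyl ether of the target, via ring A–B–C–D–E tetrabutylammonium phenoxide 21 (not isolated)
Conditions: Bu4NF (1.0 equiv), THF, 0 °C; then 16, THF, rt to 40 °C, Ar
Reagents that add atoms: none
Why: Fluoride-triggered phenoxide formation followed by metal-free O-arylation with the dimeric ring F–G aryl cation equivalent closes the seven-ring chain; oxygen is the only nucleophilic site because both ortho positions and the para position of the phenoxide are substituted.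

Step 12
Reactants: 22 octadeca-O-methyl ether of the target
Product: 23 CNP0292517.0 (target)
Conditions: BBr3 (30 equiv), CH2Cl2, −78 °C to rt, Ar; then degassed MeOH/H2O; reversed-phase purification under Ar
Reagents that add atoms: none
Why: Lewis-acid aryl methyl ether cleavage: BBr3 complexes each methoxy oxygen and bromide removes the methyl group by SN2, while the diaryl ether bonds are inert because neither aryl carbon can undergo SN2.

## Compound list

1 | 2,6-dimethoxyphenol | COc1cccc(OC)c1O | starting material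
2 | 4-iodo-2,6-dimethoxyphenol | COc1cc(I)cc(OC)c1O | intermediate
3 | 2,3,4-trimethoxyphenol | COc1ccc(O)c(OC)c1OC | starting material
4 | 6-iodo-2,3,4-trimethoxyphenol | COc1cc(I)c(O)c(OC)c1OC | intermediate (not isolated)
5 | triisopropyl(6-iodo-2,3,4-trimethoxyphenoxy)silane | COc1cc(I)c(O[Si](C(C)C)(C(C)C)C(C)C)c(OC)c1OC | intermediate
6 | 1-[hydroxy(tosyloxy)iodo]-3,4,5-trimethoxy-2-(triisopropylsilyloxy)benzene (Koser-type λ3-iodane) | COc1cc(I(O)OS(=O)(=O)c2ccc(C)cc2)c(O[Si](C(C)C)(C(C)C)C(C)C)c(OC)c1OC | intermediate (not isolated)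
7 | [3,4,5-trimethoxy-2-(triisopropylsilyloxy)phenyl](2,4,6-trimethoxyphenyl)iodonium tosylate (ring C iodonium salt) | COc1cc([I+]c2c(OC)cc(OC)cc2OC)c(O[Si](C(C)C)(C(C)C)C(C)C)c(OC)c1OC.Cc1ccc(cc1)S(=O)(=O)[O-] | intermediate
8 | triisopropyl[6-(4-iodo-2,6-dimethoxyphenoxy)-2,3,4-trimethoxyphenoxy]silane (ring B–C iodide) | COc1cc(I)cc(OC)c1Oc1cc(OC)c(OC)c(OC)c1O[Si](C(C)C)(C(C)C)C(C)C | intermediate
9 | hydroxy(tosyloxy)iodo derivative of 8 (iodine on ring B carries OH and OTs) | COc1cc(I(O)OS(=O)(=O)c2ccc(C)cc2)cc(OC)c1Oc1cc(OC)c(OC)c(OC)c1O[Si](C(C)C)(C(C)C)C(C)C | intermediate (not isolated)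
10 | {3,5-dimethoxy-4-[3,4,5-trimethoxy-2-(triisopropylsilyloxy)phenoxy]phenyl}(2,4,6-trimethoxyphenyl)iodonium tosylate (ring B–C iodonium salt) | COc1cc([I+]c2c(OC)cc(OC)cc2OC)cc(OC)c1Oc1cc(OC)c(OC)c(OC)c1O[Si](C(C)C)(C(C)C)C(C)C.Cc1ccc(cc1)S(=O)(=O)[O-] | intermediate
11 | 5-iodo-1,2,3-trimethoxybenzene | COc1cc(I)cc(OC)c1OC | starting material
12 | 5-[hydroxy(tosyloxy)iodo]-1,2,3-trimethoxybenzene | COc1cc(I(O)OS(=O)(=O)c2ccc(C)cc2)cc(OC)c1OC | intermediate (not isolated)
13 | (3,4,5-trimethoxyphenyl)(2,4,6-trimethoxyphenyl)iodonium tosylate (ring G iodonium salt) | COc1cc([I+]c2c(OC)cc(OC)cc2OC)cc(OC)c1OC.Cc1ccc(cc1)S(=O)(=O)[O-] | intermediate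
14 | 5-iodo-1,3-dimethoxy-2-(3,4,5-trimethoxyphenoxy)benzene (ring F–G iodide) | COc1cc(I)cc(OC)c1Oc1cc(OC)c(OC)c(OC)c1 | intermediate
15 | hydroxy(tosyloxy)iodo derivative of 14 | COc1cc(I(O)OS(=O)(=O)c2ccc(C)cc2)cc(OC)c1Oc1cc(OC)c(OC)c(OC)c1 | intermediate (not isolated)
16 | [3,5-dimethoxy-4-(3,4,5-trimethoxyphenoxy)phenyl](2,4,6-trimethoxyphenyl)iodonium tosylate (ring F–G iodonium salt) | COc1cc([I+]c2c(OC)cc(OC)cc2OC)cc(OC)c1Oc1cc(OC)c(OC)c(OC)c1.Cc1ccc(cc1)S(=O)(=O)[O-] | intermediate
17 | 2,4,6-trimethoxyphenol | COc1cc(OC)c(O)c(OC)c1 | starting material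
18 | triisopropyl{6-[2,6-dimethoxy-4-(2,4,6-trimethoxyphenoxy)phenoxy]-2,3,4-trimethoxyphenoxy}silane (ring A–B–C silyl ether) | COc1cc(OC)c(Oc2cc(OC)c(Oc3cc(OC)c(OC)c(OC)c3O[Si](C(C)C)(C(C)C)C(C)C)c(OC)c2)c(OC)c1 | intermediate
19 | tetrabutylammonium phenoxide of the ring A–B–C trimer (18 with O− in place of OTIPS) | COc1cc(OC)c(Oc2cc(OC)c(Oc3cc(OC)c(OC)c(OC)c3[O-])c(OC)c2)c(OC)c1.CCCC[N+](CCCC)(CCCC)CCCC | intermediate (not isolated)
20 | ring A–B–C–D–E silyl ether (18 with its ring C oxygen bonded to carbon 1 of a 3,5-dimethoxy-1,4-phenylene ring D, whose 4-oxygen carries the 3,4,5-trimethoxy-2-(triisopropylsilyloxy)phenyl ring E) | COc1cc(OC)c(Oc2cc(OC)c(Oc3cc(OC)c(OC)c(OC)c3Oc3cc(OC)c(Oc4cc(OC)c(OC)c(OC)c4O[Si](C(C)C)(C(C)C)C(C)C)c(OC)c3)c(OC)c2)c(OC)c1 | intermediate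
21 | tetrabutylammonium phenoxide of the ring A–B–C–D–E pentamer (20 with O− in place of OTIPS) | COc1cc(OC)c(Oc2cc(OC)c(Oc3cc(OC)c(OC)c(OC)c3Oc3cc(OC)c(Oc4cc(OC)c(OC)c(OC)c4[O-])c(OC)c3)c(OC)c2)c(OC)c1.CCCC[N+](CCCC)(CCCC)CCCC | intermediate (not isolated)
22 | octadeca-O-methyl ether of the target (all 18 hydroxyls as OMe) | COc1cc(OC)c(Oc2cc(OC)c(Oc3cc(OC)c(OC)c(OC)c3Oc3cc(OC)c(Oc4cc(OC)c(OC)c(OC)c4Oc4cc(OC)c(Oc5cc(OC)c(OC)c(OC)c5)c(OC)c4)c(OC)c3)c(OC)c2)c(OC)c1 | intermediate
23 | CNP0292517.0 (achiral heptameric fuhalol-type phlorotannin) | Oc1cc(O)c(Oc2cc(O)c(Oc3cc(O)c(O)c(O)c3Oc3cc(O)c(Oc4cc(O)c(O)c(O)c4Oc4cc(O)c(Oc5cc(O)c(O)c(O)c5)c(O)c4)c(O)c3)c(O)c2)c(O)c1 | target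

## Step count

Total: 12 steps. Longest linear sequence: 8 steps (3 → 5 → 7 → 8 → 10 → 18 → 20 → 22 → 23).

## Three steps most likely to fail, with fallbacks

**Step 4** (transfer of the hindered, electron-rich ortho-silyloxyaryl group of 7 to the hindered phenoxide of 2; it may be slow or compete with TMP transfer). The fallback installs the ring C oxygen after the ether bond is made. It sets out from 14, which is already made in step 7. Vilsmeier–Haack formylation (POCl3, DMF, 80 °C) attacks only the activated position of the trimethoxyphenoxy ring, ortho to the ether oxygen. This gives 6-(4-iodo-2,6-dimethoxyphenoxy)-2,3,4-trimethoxybenzaldehyde F1. Dakin-type Baeyer–Villiger oxidation (mCPBA, CH2Cl2, 0 °C) gives 6-(4-iodo-2,6-dimethoxyphenoxy)-2,3,4-trimethoxyphenyl formate F2. Methanolysis (K2CO3, MeOH) gives 6-(4-iodo-2,6-dimethoxyphenoxy)-2,3,4-trimethoxyphenol F3. Silylation (TIPSCl, imidazole, DMF) brings the fallback back to the route at 8.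

**Step 5** (peracid/sulfonic acid oxidation of the iodide of 8 in the presence of the penta-oxygenated ring C, which may be over-oxidised or attack the λ3-iodane). The fallback keeps every oxidation at the monomer stage and adds rings B and C one at a time. It sets out from 2. Silylation (TIPSCl, imidazole, DMF) gives triisopropyl(4-iodo-2,6-dimethoxyphenoxy)silane F4. mCPBA/TsOH·H2O gives 5-[hydroxy(tosyloxy)iodo]-1,3-dimethoxy-2-(triisopropylsilyloxy)benzene F5, which is trapped with 1,3,5-trimethoxybenzene as [3,5-dimethoxy-4-(triisopropylsilyloxy)phenyl](2,4,6-trimethoxyphenyl)iodonium tosylate F6. Phenol 17 is O-arylated with F6 (Cs2CO3, MeCN) to give [2,6-dimethoxy-4-(2,4,6-trimethoxyphenoxy)phenoxy]triisopropylsilane F7. Bu4NF liberates tetrabutylammonium 2,6-dimethoxy-4-(2,4,6-trimethoxyphenoxy)phenoxide F8, which is arylated with 7, and the fallback comes back to the route at 18. For the second unit, 19 (from 18 and Bu4NF) is arylated with F6 to give the ring A–B–C–D silyl ether F9. Bu4NF converts it into the ring A–B–C–D tetrabutylammonium phenoxide F10, which is arylated with 7, and the route is rejoined at 20.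

**Step 12** (eighteen-fold demethylation; partly methylated material and air oxidation of the pyrogallol-type rings make direct isolation difficult). The fallback is capture and release and sets out from 22. After the BBr3 cleavage and methanol quench, the crude polyphenol is not purified but peracetylated (Ac2O, pyridine, Ar) to the octadecaacetate of the target F11. This is air-stable and can be purified on silica, which removes incompletely demethylated material. Acid methanolysis (AcCl in degassed MeOH, Ar) then releases the free polyphenol, and the fallback comes back to the route at 23.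

## Further compounds

F1 | step 4 | 6-(4-iodo-2,6-dimethoxyphenoxy)-2,3,4-trimethoxybenzaldehyde | COc1cc(I)cc(OC)c1Oc1cc(OC)c(OC)c(OC)c1C=O
F2 | step 4 | 6-(4-iodo-2,6-dimethoxyphenoxy)-2,3,4-trimethoxyphenyl formate | COc1cc(I)cc(OC)c1Oc1cc(OC)c(OC)c(OC)c1OC=O
F3 | step 4 | 6-(4-iodo-2,6-dimethoxyphenoxy)-2,3,4-trimethoxyphenol | COc1cc(I)cc(OC)c1Oc1cc(OC)c(OC)c(OC)c1O
F4 | step 5 | triisopropyl(4-iodo-2,6-dimethoxyphenoxy)silane | COc1cc(I)cc(OC)c1O[Si](C(C)C)(C(C)C)C(C)C
F5 | step 5 | 5-[hydroxy(tosyloxy)iodo]-1,3-dimethoxy-2-(triisopropylsilyloxy)benzene | COc1cc(I(O)OS(=O)(=O)c2ccc(C)cc2)cc(OC)c1O[Si](C(C)C)(C(C)C)C(C)C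
F6 | step 5 | [3,5-dimethoxy-4-(triisopropylsilyloxy)phenyl](2,4,6-trimethoxyphenyl)iodonium tosylate | COc1cc([I+]c2c(OC)cc(OC)cc2OC)cc(OC)c1O[Si](C(C)C)(C(C)C)C(C)C.Cc1ccc(cc1)S(=O)(=O)[O-]
F7 | step 5 | [2,6-dimethoxy-4-(2,4,6-trimethoxyphenoxy)phenoxy]triisopropylsilane | COc1cc(OC)c(Oc2cc(OC)c(O[Si](C(C)C)(C(C)C)C(C)C)c(OC)c2)c(OC)c1
F8 | step 5 | tetrabutylammonium 2,6-dimethoxy-4-(2,4,6-trimethoxyphenoxy)phenoxide | COc1cc(OC)c(Oc2cc(OC)c([O-])c(OC)c2)c(OC)c1.CCCC[N+](CCCC)(CCCC)CCCC
F9 | step 5 | ring A–B–C–D silyl ether (19 O-arylated with the 3,5-dimethoxy-4-(triisopropylsilyloxy)phenyl group) | COc1cc(OC)c(Oc2cc(OC)c(Oc3cc(OC)c(OC)c(OC)c3Oc3cc(OC)c(O[Si](C(C)C)(C(C)C)C(C)C)c(OC)c3)c(OC)c2)c(OC)c1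
F10 | step 5 | tetrabutylammonium phenoxide of the ring A–B–C–D tetramer | COc1cc(OC)c(Oc2cc(OC)c(Oc3cc(OC)c(OC)c(OC)c3Oc3cc(OC)c([O-])c(OC)c3)c(OC)c2)c(OC)c1.CCCC[N+](CCCC)(CCCC)CCCC
F11 | step 12 | octadecaacetate of the target | CC(=O)Oc1cc(OC(C)=O)c(Oc2cc(OC(C)=O)c(Oc3cc(OC(C)=O)c(OC(C)=O)c(OC(C)=O)c3Oc3cc(OC(C)=O)c(Oc4cc(OC(C)=O)c(OC(C)=O)c(OC(C)=O)c4Oc4cc(OC(C)=O)c(Oc5cc(OC(C)=O)c(OC(C)=O)c(OC(C)=O)c5)c(OC(C)=O)c4)c(OC(C)=O)c3)c(OC(C)=O)c2)c(OC(C)=O)c1
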